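**Retrosynthetic overview**
1. The two inter-unit C15–O ester bonds are cut first: the mixed anhydride 20 of acid 19 acylates the neopentyl C15–OH of unit A, then a second portion of 20 acylates the dimer. All three units come from one monomer, 14.
2. In 14 the C11–O ether bond is cut at the acyclic stage: (2E,6E)-farnesyl bromide plus the (2R,3S)-isocitrate hydroxy triester 6 (O-allylation), so no ether has to be forced onto the hindered decalin.
3. 6 comes from D-malic acid by anti-selective enolate alkylation, which sets C3'.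
4. The C15–O bond comes from allylic oxidation; a Sharpless epoxide relays chirality; one radical cascade closes ring A (C4–C5 bond) and then ring B (C9–C10 bond) and leaves the 8(12)-alkene; the relay oxygen at C3 is then removed.
5. Ring order: A then B within each unit, before the units are joined; a tert-butyl-to-methyl ester switch turns the common monomer into unit A.

Assumption: D-malic acid, (2E,6E)-farnesyl bromide and all named reagents are bought. Names use drimane numbering (C11 = OCH2 on C9, C12 = exocyclic methylene carbon, C15 = 4α-OCH2 on C4) and, for isocitrate, C1' carboxyl (on the ether carbon C2'), central carboxyl (on C3') and terminal carboxyl (CH2CO2); unit A carries the free central acid and unit C the free C15–OH.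

**Route**

Step 1
Reactants: 1 (R)-malic acid
Product: 3 (R)-malic acid 1-methyl ester, via O-trifluoroacetylmalic anhydride 2 (not isolated)
Conditions: (CF3CO)2O, 0 °C to rt; evaporate; MeOH, rt
Reagents that add atoms: methanol (CO)
Why: Regioselective alcoholysis of the O-acylated cyclic anhydride at the carbonyl next to the acyloxy carbon differentiates the two carboxyls; the C2 stereocentre comes from D-malic acid and is untouched.

Step 2
Reactants: 3 (R)-malic acid 1-methyl ester
Product: 4 1-methyl 4-allyl (R)-malate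
Conditions: allyl bromide, KHCO3, DMF, rt
Reagents that add atoms: allyl bromide (C=CCBr)
Why: Carboxylate O-alkylation (SN2) installs the allyl ester that later unmasks the central carboxyl; no stereocentre is affected.

Step 3
Reactants: 4 1-methyl 4-allyl (R)-malate
Product: 6 hydroxy triester (methyl/allyl/tert-butyl isocitrate), via dilithium alkoxide enolate 5 (not isolated)
Conditions: LiN(SiMe3)2 (2.2 equiv), THF, −78 to −20 °C; BrCH2CO2tBu, −78 °C; AcOH quench
Reagents that add atoms: tert-butyl bromoacetate (BrCC(=O)OC(C)(C)C)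
Why: Frater–Seebach alkylation, in which the chelated alkoxide–enolate dianion is alkylated anti to the C2–O bond and sets C3' as S (natural isocitrate, expected dr about 9:1).

Step 4
Reactants: 6 hydroxy triester; 7 (2E,6E)-farnesyl bromide
Product: 8 farnesyl isocitrate ether
Conditions: Ag2O (2 equiv), 7 (2 equiv), 4 Å molecular sieves, Et2O, dark, rt, 48 h
Reagents that add atoms: none
Why: Silver-oxide-promoted Williamson O-allylation (SN2 at the primary allylic carbon) forms the key C11–O ether bond under neutral conditions that avoid lactonization and epimerization; no stereocentre is formed and both E-alkenes are kept.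

Step 5
Reactants: 8 farnesyl isocitrate ether
Product: 9 12-hydroxyfarnesyl isocitrate ether
Conditions: SeO2 (0.3 equiv), salicylic acid (0.1 equiv), tBuOOH (3 equiv), CH2Cl2, 0 °C to rt
Reagents that add atoms: tert-butyl hydroperoxide (CC(C)(C)OO)
Why: Riley allylic oxidation (ene reaction then 2,3-sigmatropic shift) hydroxylates the E-methyl of the terminal, most electron-rich trisubstituted alkene and makes the future C15–O bond; no stereocentre is formed.

Step 6
Reactants: 9 12-hydroxyfarnesyl isocitrate ether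
Product: 11 (10S,11S)-epoxy silyl ether, via epoxy alcohol 10 (not isolated)
Conditions: Ti(OiPr)4 (10 mol%), L-(+)-diethyl tartrate (12 mol%), tBuOOH, 4 Å molecular sieves, CH2Cl2, −20 °C; then TBSCl, imidazole, 0 °C to rt
Reagents that add atoms: tert-butyl hydroperoxide (CC(C)(C)OO); tert-butyldimethylsilyl chloride (CC(C)(C)[Si](C)(C)Cl)
Why: Sharpless asymmetric epoxidation, where L-(+)-tartrate delivers oxygen to the face that gives the 10S,11S epoxide (reagent control), followed by in-situ silylation of the primary alcohol.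

Step 7
Reactants: 11 (10S,11S)-epoxy silyl ether
Product: 12 3β-hydroxy bicyclic monomer
Conditions: Cp2TiCl2 (10 mol%), Co(salen) (C16H14CoN2O2, 2 mol%), Zn (20 mol%), 2,4,6-collidine·HCl (30 mol%), THF (0.02 M), rt
Reagents that add atoms: none
Why: Proposed new method: a redox-neutral titanium/cobalt radical redox-relay cycloisomerization in which Cp2TiCl (trivalent titanium, from Cp2TiCl2 and Zn) opens the epoxide at the more substituted C11 to a freely rotating β-titanoxy tertiary radical, this closes ring A (6-endo onto C6=C7 through a chair in which the titanoxy group and the larger silyloxymethyl group sit pseudo-equatorial, away from the axial methyl of the alkene) and then ring B (6-endo onto C2=C3), and divalent cobalt abstracts a hydrogen atom from the methyl on the resulting C8 radical to give the 8(12)-alkene while the cobalt hydride returns proton and electron to titanium through collidinium; the 10S epoxide carbon becomes C3 (3β-OH) and relays the configuration of C4 (4α-CH2OTBS), C5 (α-H), C9 (β-CH2O) and C10 (β-CH3); the closest known reactions are the Cp2TiCl-mediated radical cyclization of epoxypolyenes and the titanium/cobalt-catalysed isomerization of epoxides to allylic alcohols.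

Step 8
Reactants: 12 3β-hydroxy bicyclic monomer
Product: 13 3-O-(imidazol-1-yl)thiocarbonyl derivative
Conditions: 1,1'-thiocarbonyldiimidazole, DMAP (cat.), ClCH2CH2Cl, 70 °C
Reagents that add atoms: 1,1'-thiocarbonyldiimidazole (S=C(n1ccnc1)n1ccnc1)
Why: Thioacylation of the hindered equatorial alcohol gives the Barton–McCombie substrate; no stereocentre changes.

Step 9
Reactants: 13 3-O-(imidazol-1-yl)thiocarbonyl derivative
Product: 14 monomer (15-OTBS; central allyl ester; terminal tert-butyl ester)
Conditions: Bu3SnH, AIBN (cat.), toluene, 100 °C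
Reagents that add atoms: none
Why: Barton–McCombie radical deoxygenation removes the relay oxygen; the secondary C3 radical is reduced by the stannane and C3 is no longer a stereocentre.

Step 10
Reactants: 14 monomer
Product: 17 unit A silyl ether (terminal methyl ester), via trimethylsilyl ester 15 (not isolated), via carboxylic acid 16 (not isolated)
Conditions: Me3SiOTf, 2,6-lutidine, CH2Cl2, 0 °C; MeOH; then Me3SiCHN2, toluene/MeOH, 0 °C
Reagents that add atoms: (trimethylsilyl)diazomethane (C[Si](C)(C)C=[N+]=[N-])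
Why: Silyl-triflate cleavage of the tert-butyl ester (loss of isobutene, no protic acid) then diazoalkane O-methylation turns the terminal carboxyl into the methyl ester of unit A without touching the allyl ester, the silyl ether or the exocyclic alkene; no stereocentre is affected.

Step 11
Reactants: 17 unit A silyl ether
Product: 18 unit A alcohol
Conditions: HF·pyridine, pyridine, THF, 0 °C to rt
Reagents that add atoms: none
Why: Fluoride-mediated desilylation frees the neopentyl C15–OH acceptor.

Step 12
Reactants: 14 monomer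
Product: 19 unit B/C acid (central CO2H; 15-OTBS; terminal tert-butyl ester)
Conditions: Pd(PPh3)4 (5 mol%), morpholine, THF, rt
Reagents that add atoms: none
Why: Tsuji–Trost deallylation (zerovalent palladium, morpholine as allyl acceptor) unmasks only the central carboxyl.

Step 13
Reactants: 19 unit B/C acid
Product: 20 mixed anhydride of 19 with 2,4,6-trichlorobenzoic acid
Conditions: 2,4,6-trichlorobenzoyl chloride (1.05 equiv), Et3N, THF, 0 °C to rt; filter under Ar, evaporate; kept as a toluene solution at −20 °C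
Reagents that add atoms: 2,4,6-trichlorobenzoyl chloride (O=C(Cl)c1c(Cl)cc(Cl)cc1Cl)
Why: First stage of the Yamaguchi esterification (acylation of the triethylammonium carboxylate by the aroyl chloride) gives a mixed anhydride whose aroyl carbonyl is shielded by two ortho chlorines; it is made once on all of 19 and its solution is divided between the two inter-unit couplings; no stereocentre is affected.

Step 14
Reactants: 20 mixed anhydride; 18 unit A alcohol
Product: 21 dimer silyl ether
Conditions: 20 (1.3 equiv), DMAP (2 equiv), toluene, rt to 40 °C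
Reagents that add atoms: none
Why: Second stage of the Yamaguchi esterification (DMAP attacks the unshielded aliphatic carbonyl and the acylpyridinium transfers the acyl group to the neopentyl alcohol) forms the first inter-unit C15–O ester bond; the C3' centre next to the activated carbonyl is kept by staying at or below 40 °C.

Step 15
Reactants: 21 dimer silyl ether
Product: 22 dimer alcohol
Conditions: HF·pyridine, pyridine, THF, 0 °C to rt
Reagents that add atoms: none
Why: Fluoride-mediated desilylation frees the C15–OH of unit B; the tert-butyl, allyl and methyl esters are inert.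

Step 16
Reactants: 20 mixed anhydride; 22 dimer alcohol
Product: 23 protected trimer
Conditions: 20 (1.3 equiv), DMAP (2 equiv), toluene, rt to 40 °C
Reagents that add atoms: none
Why: A second DMAP-mediated acyl transfer from the Yamaguchi mixed anhydride forms the second inter-unit C15–O ester bond; no stereocentre is formed.

Step 17
Reactants: 23 protected trimer
Product: 24 trimer mono-acid
Conditions: Pd(PPh3)4 (5 mol%), morpholine, THF, rt
Reagents that add atoms: none
Why: Tsuji–Trost deallylation (zerovalent palladium) frees the central carboxyl of unit A, the only allyl ester left.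

Step 18
Reactants: 24 trimer mono-acid
Product: 26 target, via tris(trimethylsilyl) ester 25 (not isolated)
Conditions: Me3SiOTf, 2,6-lutidine, CH2Cl2, 0 °C; then HF·pyridine, THF, 0 °C to rt
Reagents that add atoms: none
Why: Silyl-triflate cleavage turns both tert-butyl esters into silyl esters without protic acid, so the three exocyclic alkenes are not isomerized, and fluoride then removes every silyl group; methyl esters and inter-unit esters are untouched.

**Compound list**

1 | (R)-malic acid, (2R)-2-hydroxybutanedioic acid | O[C@@H](C(=O)O)CC(=O)O | starting material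
2 | (3R)-2,5-dioxooxolan-3-yl trifluoroacetate (O-trifluoroacetylmalic anhydride) | O=C1C[C@@H](OC(=O)C(F)(F)F)C(=O)O1 | intermediate
3 | (3R)-3-hydroxy-4-methoxy-4-oxobutanoic acid | O[C@@H](C(=O)OC)CC(=O)O | intermediate
4 | 1-methyl 4-prop-2-enyl (2R)-2-hydroxybutanedioate | O[C@@H](C(=O)OC)CC(=O)OCC=C | intermediate
5 | dilithium salt of 4 (C2 alkoxide, C3 allyl-ester enolate; 2R) | [Li+].[Li+].[O-][C@@H](C(=O)OC)C=C([O-])OCC=C | intermediate
6 | 1-methyl 2-prop-2-enyl 3-tert-butyl (1R,2S)-1-hydroxypropane-1,2,3-tricarboxylate | O[C@@H](C(=O)OC)[C@H](CC(=O)OC(C)(C)C)C(=O)OCC=C | intermediate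
7 | (2E,6E)-1-bromo-3,7,11-trimethyldodeca-2,6,10-triene | CC(C)=CCC/C(C)=C/CC/C(C)=C/CBr | starting material
8 | 1-methyl 2-prop-2-enyl 3-tert-butyl (1R,2S)-1-{[(2E,6E)-3,7,11-trimethyldodeca-2,6,10-trien-1-yl]oxy}propane-1,2,3-tricarboxylate | CC(C)=CCC/C(C)=C/CC/C(C)=C/CO[C@@H](C(=O)OC)[C@H](CC(=O)OC(C)(C)C)C(=O)OCC=C | intermediate
9 | as 8 with a (2E,6E,10E)-12-hydroxy-3,7,11-trimethyldodeca-2,6,10-trien-1-yl ether group | OC/C(C)=C/CC/C(C)=C/CC/C(C)=C/CO[C@@H](C(=O)OC)[C@H](CC(=O)OC(C)(C)C)C(=O)OCC=C | intermediate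
10 | as 8 with a (2E,6E)-9-[(2S,3S)-3-(hydroxymethyl)-3-methyloxiran-2-yl]-3,7-dimethylnona-2,6-dien-1-yl ether group | OC[C@]1(C)O[C@H]1CC/C(C)=C/CC/C(C)=C/CO[C@@H](C(=O)OC)[C@H](CC(=O)OC(C)(C)C)C(=O)OCC=C | intermediate
11 | tert-butyldimethylsilyl ether of 10 | CC(C)(C)[Si](C)(C)OC[C@]1(C)O[C@H]1CC/C(C)=C/CC/C(C)=C/CO[C@@H](C(=O)OC)[C@H](CC(=O)OC(C)(C)C)C(=O)OCC=C | intermediate
12 | 1-methyl 2-prop-2-enyl 3-tert-butyl (1R,2S)-1-{[(1S,4aR,5R,6S,8aS)-5-(tert-butyldimethylsilyloxymethyl)-6-hydroxy-5,8a-dimethyl-2-methylidenedecahydronaphthalen-1-yl]methoxy}propane-1,2,3-tricarboxylate (drimane: 3β-OH, 4α-CH2OTBS, 5α-H, 9β-CH2O, 10β-CH3) | C=C1CC[C@H]2[C@](C)(CO[Si](C)(C)C(C)(C)C)[C@@H](O)CC[C@]2(C)[C@H]1CO[C@@H](C(=O)OC)[C@H](CC(=O)OC(C)(C)C)C(=O)OCC=C | intermediate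
13 | 12 with the 3β-OH as O-(1H-imidazol-1-ylcarbonothioyl) ester | C=C1CC[C@H]2[C@](C)(CO[Si](C)(C)C(C)(C)C)[C@@H](OC(=S)n3ccnc3)CC[C@]2(C)[C@H]1CO[C@@H](C(=O)OC)[C@H](CC(=O)OC(C)(C)C)C(=O)OCC=C | intermediate
14 | 1-methyl 2-prop-2-enyl 3-tert-butyl (1R,2S)-1-{[(1S,4aR,5R,8aS)-5-(tert-butyldimethylsilyloxymethyl)-5,8a-dimethyl-2-methylidenedecahydronaphthalen-1-yl]methoxy}propane-1,2,3-tricarboxylate | C=C1CC[C@H]2[C@](C)(CO[Si](C)(C)C(C)(C)C)CCC[C@]2(C)[C@H]1CO[C@@H](C(=O)OC)[C@H](CC(=O)OC(C)(C)C)C(=O)OCC=C | intermediate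
15 | 14 with the terminal carboxyl as trimethylsilyl ester | C=C1CC[C@H]2[C@](C)(CO[Si](C)(C)C(C)(C)C)CCC[C@]2(C)[C@H]1CO[C@@H](C(=O)OC)[C@H](CC(=O)O[Si](C)(C)C)C(=O)OCC=C | intermediate
16 | 14 with the terminal carboxyl free | C=C1CC[C@H]2[C@](C)(CO[Si](C)(C)C(C)(C)C)CCC[C@]2(C)[C@H]1CO[C@@H](C(=O)OC)[C@H](CC(=O)O)C(=O)OCC=C | intermediate
17 | 14 with the terminal carboxyl as methyl ester (1,3-dimethyl 2-prop-2-enyl triester; 15-OTBS) | C=C1CC[C@H]2[C@](C)(CO[Si](C)(C)C(C)(C)C)CCC[C@]2(C)[C@H]1CO[C@@H](C(=O)OC)[C@H](CC(=O)OC)C(=O)OCC=C | intermediate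
18 | 17 with free C15–OH (unit A alcohol) | C=C1CC[C@H]2[C@](C)(CO)CCC[C@]2(C)[C@H]1CO[C@@H](C(=O)OC)[C@H](CC(=O)OC)C(=O)OCC=C | intermediate
19 | 14 with the central carboxyl free (unit B/C acid) | C=C1CC[C@H]2[C@](C)(CO[Si](C)(C)C(C)(C)C)CCC[C@]2(C)[C@H]1CO[C@@H](C(=O)OC)[C@H](CC(=O)OC(C)(C)C)C(=O)O | intermediate
20 | mixed anhydride of 19 (central carboxyl) with 2,4,6-trichlorobenzoic acid | C=C1CC[C@H]2[C@](C)(CO[Si](C)(C)C(C)(C)C)CCC[C@]2(C)[C@H]1CO[C@@H](C(=O)OC)[C@H](CC(=O)OC(C)(C)C)C(=O)OC(=O)c1c(Cl)cc(Cl)cc1Cl | intermediate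
21 | dimer silyl ether: central carboxyl of 19 (unit B, 15-OTBS, terminal tert-butyl ester) esterified with the C15–OH of 18 (unit A, central allyl ester, terminal methyl ester) | C=C1CC[C@H]2[C@](C)(COC(=O)[C@@H](CC(=O)OC(C)(C)C)[C@@H](OC[C@H]3C(=C)CC[C@H]4[C@](C)(CO[Si](C)(C)C(C)(C)C)CCC[C@]34C)C(=O)OC)CCC[C@]2(C)[C@H]1CO[C@@H](C(=O)OC)[C@H](CC(=O)OC)C(=O)OCC=C | intermediate
22 | dimer alcohol: 21 with free C15–OH on unit B | C=C1CC[C@H]2[C@](C)(COC(=O)[C@@H](CC(=O)OC(C)(C)C)[C@@H](OC[C@H]3C(=C)CC[C@H]4[C@](C)(CO)CCC[C@]34C)C(=O)OC)CCC[C@]2(C)[C@H]1CO[C@@H](C(=O)OC)[C@H](CC(=O)OC)C(=O)OCC=C | intermediate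
23 | protected trimer: central carboxyl of a second 19 (unit C, 15-OTBS) esterified with the C15–OH of 22 | C=C1CC[C@H]2[C@](C)(COC(=O)[C@@H](CC(=O)OC(C)(C)C)[C@@H](OC[C@H]3C(=C)CC[C@H]4[C@](C)(COC(=O)[C@@H](CC(=O)OC(C)(C)C)[C@@H](OC[C@H]5C(=C)CC[C@H]6[C@](C)(CO[Si](C)(C)C(C)(C)C)CCC[C@]56C)C(=O)OC)CCC[C@]34C)C(=O)OC)CCC[C@]2(C)[C@H]1CO[C@@H](C(=O)OC)[C@H](CC(=O)OC)C(=O)OCC=C | intermediate
24 | trimer mono-acid: 23 with the central carboxyl of unit A free | C=C1CC[C@H]2[C@](C)(COC(=O)[C@@H](CC(=O)OC(C)(C)C)[C@@H](OC[C@H]3C(=C)CC[C@H]4[C@](C)(COC(=O)[C@@H](CC(=O)OC(C)(C)C)[C@@H](OC[C@H]5C(=C)CC[C@H]6[C@](C)(CO[Si](C)(C)C(C)(C)C)CCC[C@]56C)C(=O)OC)CCC[C@]34C)C(=O)OC)CCC[C@]2(C)[C@H]1CO[C@@H](C(=O)OC)[C@H](CC(=O)OC)C(=O)O | intermediate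
25 | tris(trimethylsilyl) ester: terminal carboxyls of units B and C and central carboxyl of unit A as Me3Si esters; unit C 15-OTBS | C=C1CC[C@H]2[C@](C)(COC(=O)[C@@H](CC(=O)O[Si](C)(C)C)[C@@H](OC[C@H]3C(=C)CC[C@H]4[C@](C)(COC(=O)[C@@H](CC(=O)O[Si](C)(C)C)[C@@H](OC[C@H]5C(=C)CC[C@H]6[C@](C)(CO[Si](C)(C)C(C)(C)C)CCC[C@]56C)C(=O)OC)CCC[C@]34C)C(=O)OC)CCC[C@]2(C)[C@H]1CO[C@@H](C(=O)OC)[C@H](CC(=O)OC)C(=O)O[Si](C)(C)C | intermediate
26 | target | C=C1CC[C@H]2[C@](C)(COC(=O)[C@@H](CC(=O)O)[C@@H](OC[C@H]3C(=C)CC[C@H]4[C@](C)(COC(=O)[C@@H](CC(=O)O)[C@@H](OC[C@H]5C(=C)CC[C@H]6[C@](C)(CO)CCC[C@]56C)C(=O)OC)CCC[C@]34C)C(=O)OC)CCC[C@]2(C)[C@H]1CO[C@@H](C(=O)OC)[C@H](CC(=O)OC)C(=O)O | target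

**Step count**

Total step count: 18. Longest linear sequence: 16 (steps 1–9, then 12–18).

**Three steps most likely to fail**

Step 7 (the proposed new cycloisomerization). The cobalt catalyst may abstract hydrogen before both rings have closed, the cobalt hydride may isomerize alkenes, the C8 radical may take the activated hydrogen at C2', or the freely rotating C11 radical may give some of the C4 epimer. The fallback sets out from 11 and comes back at 12. It drops the catalytic redox relay for the established stoichiometric reductive radical cyclization: Cp2TiCl, made from Cp2TiCl2 (2.2 equiv) and Mn dust in THF, opens the epoxide, and after the same two ring closures a second titanium centre traps the C8 radical and β-hydride elimination releases the exocyclic alkene. This is known chemistry for epoxypolyenes and makes no new compound F0.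

Step 5 (allylic oxidation of the valuable ether 8). Internal allylic positions may compete, the alcohol may over-oxidize to the enal, and conversion is typically partial. The fallback sets out from 6 and comes back at 11; it installs the C12 oxygen before the ether bond is made. Commercial (2E,6E)-farnesyl acetate, the substrate on which this SeO2/tBuOOH oxidation is established, gives (2E,6E,10E)-12-hydroxyfarnesyl acetate F1. Sharpless epoxidation with L-(+)-diethyl tartrate gives epoxy alcohol acetate F2, silylated in the same flask to epoxy silyl ether acetate F3. K2CO3 in MeOH removes the acetate to give epoxy silyl ether alcohol F4; MsCl/Et3N gives mesylate F5 and LiBr gives epoxy silyl ether bromide F6. Ag2O-mediated O-alkylation of 6 with F6, as in step 4, gives 11.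

Step 14 (and likewise step 16). A neopentyl alcohol meets an α-branched acyl donor whose acylpyridinium form can epimerize at C3' or lose the β-alkoxy group under DMAP, and the stored mixed anhydride 20 may partly disproportionate to the symmetric anhydride of 19. The fallback sets out from 19 and comes back at 21; it bypasses 20 and replaces base-mediated acylpyridinium activation by thiophilic-metal activation of a thioester. 19 with 2,2'-dipyridyl disulfide and PPh3 gives S-(pyridin-2-yl) thioester F7, which AgOSO2CF3, buffered with 2,6-di-tert-butylpyridine, couples with 18 in toluene to give 21. The same thioester couples with 22 to give 23.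

**Further compounds**

F0 | step 7 | none | none
F1 | step 5 | (2E,6E,10E)-12-hydroxy-3,7,11-trimethyldodeca-2,6,10-trien-1-yl acetate | OC/C(C)=C/CC/C(C)=C/CC/C(C)=C/COC(C)=O
F2 | step 5 | (2E,6E)-9-[(2S,3S)-3-(hydroxymethyl)-3-methyloxiran-2-yl]-3,7-dimethylnona-2,6-dien-1-yl acetate | OC[C@]1(C)O[C@H]1CC/C(C)=C/CC/C(C)=C/COC(C)=O
F3 | step 5 | tert-butyldimethylsilyl ether of F2 | CC(C)(C)[Si](C)(C)OC[C@]1(C)O[C@H]1CC/C(C)=C/CC/C(C)=C/COC(C)=O
F4 | step 5 | (2E,6E)-9-[(2S,3S)-3-(tert-butyldimethylsilyloxymethyl)-3-methyloxiran-2-yl]-3,7-dimethylnona-2,6-dien-1-ol | CC(C)(C)[Si](C)(C)OC[C@]1(C)O[C@H]1CC/C(C)=C/CC/C(C)=C/CO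
F5 | step 5 | methanesulfonate of F4 | CC(C)(C)[Si](C)(C)OC[C@]1(C)O[C@H]1CC/C(C)=C/CC/C(C)=C/COS(C)(=O)=O
F6 | step 5 | bromide from F4 (1-bromo in place of 1-OH) | CC(C)(C)[Si](C)(C)OC[C@]1(C)O[C@H]1CC/C(C)=C/CC/C(C)=C/CBr
F7 | step 14 | S-(pyridin-2-yl) thioester of 19 at the central carboxyl | C=C1CC[C@H]2[C@](C)(CO[Si](C)(C)C(C)(C)C)CCC[C@]2(C)[C@H]1CO[C@@H](C(=O)OC)[C@H](CC(=O)OC(C)(C)C)C(=O)Sc1ccccn1
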